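**Retrosynthetic overview**
1. The target is read as epicatechin-(4β→6)-epicatechin-(4β→6)-epicatechin; the last step is hydrogenolysis of fourteen benzyl ethers and three C8–Br blocking groups.
2. Key disconnection: both C4–C6 interflavan bonds and both C4–C4a bonds of the middle and top units are cut together. Two open-chain (2S,3R)-3-aryl-3-aryloxy-2-benzyloxypropanals annulate in one flask onto an 8-bromoepicatechin nucleophile.
3. The aldehyde comes from D-glyceraldehyde acetonide (C3, C4 and the C3 stereocentre), an aryl Grignard reagent (ring B, Felkin addition) and a Mitsunobu inversion with a bromophloroglucinol ether (ring A, C2 stereocentre).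
4. The bottom unit is (−)-epicatechin, O-benzylated and brominated at C8 so that only C6 can react.
5. Ring order: the bottom-unit rings are preformed; ring C of the middle unit closes first and ring C of the top unit second, both in the same operation.

Assumption: all three units are (2R,3R) with both C4 aryl bonds trans to the neighbouring O3, as read from the SMILES; 3,5-bis(benzyloxy)phenol, 4-bromo-1,2-bis(benzyloxy)benzene and (R)-glyceraldehyde acetonide are taken as catalogue chemicals.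

**Route**

Step 1
Reactants: 1 (−)-epicatechin
Product: 2 5,7,3',4'-tetra-O-benzyl-(−)-epicatechin
Conditions: BnBr (4.5 equiv), K2CO3 (5 equiv), DMF, 0 °C → rt
Reagents that add atoms: benzyl bromide, BrCc1ccccc1
Why: Williamson etherification in which carbonate deprotonates only the four phenols, so the secondary 3-OH stays free and no stereocentre is touched.

Step 2
Reactants: 2 5,7,3',4'-tetra-O-benzyl-(−)-epicatechin
Product: 3 8-bromo-5,7,3',4'-tetra-O-benzyl-(−)-epicatechin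
Conditions: NBS (1.0 equiv), CH2Cl2, −78 °C → rt
Reagents that add atoms: N-bromosuccinimide, O=C1CCC(=O)N1Br
Why: Electrophilic aromatic bromination goes to C8, the more reactive A-ring carbon of 5,7-di-O-benzyl flavans, which leaves C6 as the only nucleophilic carbon.

Step 3
Reactants: 4 3,5-bis(benzyloxy)phenol
Product: 5 2-bromo-3,5-bis(benzyloxy)phenol
Conditions: NBS (1.0 equiv), iPr2NH (10 mol%), CH2Cl2, −78 → 0 °C
Reagents that add atoms: N-bromosuccinimide, O=C1CCC(=O)N1Br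
Why: Amine-catalysed ortho-selective electrophilic bromination of a phenol puts Br next to the OH (future C8), and the minor para isomer is removed by chromatography.

Step 4
Reactants: 6 4-bromo-1,2-bis(benzyloxy)benzene; 7 (R)-2,2-dimethyl-1,3-dioxolane-4-carbaldehyde
Product: 9 (S)-[3,4-bis(benzyloxy)phenyl][(4R)-2,2-dimethyl-1,3-dioxolan-4-yl]methanol, via arylmagnesium bromide 8 (not isolated)
Conditions: Mg, THF, 45 °C; then 7, THF, −78 → −20 °C; H2O
Reagents that add atoms: none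
Why: Grignard addition under Felkin–Anh control (aryl enters anti to the α C–O bond) gives mainly the anti (1S) carbinol, the dioxolane centre coming from D-glyceraldehyde; the syn epimer is removed by chromatography.

Step 5
Reactants: 9 (S)-[3,4-bis(benzyloxy)phenyl][(4R)-2,2-dimethyl-1,3-dioxolan-4-yl]methanol; 5 2-bromo-3,5-bis(benzyloxy)phenol
Product: 10 (4R)-4-[(R)-[3,4-bis(benzyloxy)phenyl][2-bromo-3,5-bis(benzyloxy)phenoxy]methyl]-2,2-dimethyl-1,3-dioxolane
Conditions: PPh3, DIAD, toluene, −20 °C → rt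
Reagents that add atoms: none
Why: Mitsunobu etherification displaces the activated benzylic oxygen by the phenol with SN2 inversion (S → R), giving the threo aryloxy/oxygen pair that becomes the 2,3-cis ring; low temperature and a non-polar solvent suppress ionisation.

Step 6
Reactants: 10 (4R)-4-[(R)-[3,4-bis(benzyloxy)phenyl][2-bromo-3,5-bis(benzyloxy)phenoxy]methyl]-2,2-dimethyl-1,3-dioxolane
Product: 11 (4R)-4-[(R)-[3,4-bis(benzyloxy)phenyl][2-bromo-3,5-bis(benzyloxy)phenoxy]methyl]-2-phenyl-1,3-dioxolane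
Conditions: PhCH(OMe)2 (4 equiv), CSA (5 mol%), MeCN, 40 °C, 150 mbar
Reagents that add atoms: benzaldehyde dimethyl acetal, COC(OC)c1ccccc1
Why: Acid-catalysed transacetalisation is driven by distilling off 2,2-dimethoxypropane; the two carbon stereocentres are untouched and the new acetal carbon (both epimers) is destroyed in the next step.

Step 7
Reactants: 11 (4R)-4-[(R)-[3,4-bis(benzyloxy)phenyl][2-bromo-3,5-bis(benzyloxy)phenoxy]methyl]-2-phenyl-1,3-dioxolane
Product: 12 (2R,3R)-2-(benzyloxy)-3-[3,4-bis(benzyloxy)phenyl]-3-[2-bromo-3,5-bis(benzyloxy)phenoxy]propan-1-ol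
Conditions: iBu2AlH (3 equiv), CH2Cl2, −78 → 0 °C; then aq potassium sodium tartrate
Reagents that add atoms: none
Why: Regioselective reductive opening of the benzylidene acetal, in which aluminium binds the less hindered primary oxygen and hydride cleaves that C–O bond, leaves the benzyl ether on the secondary oxygen.

Step 8
Reactants: 12 (2R,3R)-2-(benzyloxy)-3-[3,4-bis(benzyloxy)phenyl]-3-[2-bromo-3,5-bis(benzyloxy)phenoxy]propan-1-ol
Product: 13 (2S,3R)-2-(benzyloxy)-3-[3,4-bis(benzyloxy)phenyl]-3-[2-bromo-3,5-bis(benzyloxy)phenoxy]propanal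
Conditions: Dess–Martin periodinane, CH2Cl2, 0 °C → rt
Reagents that add atoms: none
Why: Dess–Martin oxidation of the primary alcohol is mild and non-basic, so the α-benzyloxy stereocentre does not epimerise (the descriptor changes from R to S only through priority).

Step 9
Reactants: 3 8-bromo-5,7,3',4'-tetra-O-benzyl-(−)-epicatechin; 13 (2S,3R)-2-(benzyloxy)-3-[3,4-bis(benzyloxy)phenyl]-3-[2-bromo-3,5-bis(benzyloxy)phenoxy]propanal (two molecules)
Product: 16 [3,5,7,3',4'-penta-O-benzyl-8-bromoepicatechin]-(4β→6)-[3,5,7,3',4'-penta-O-benzyl-8-bromoepicatechin]-(4β→6)-[5,7,3',4'-tetra-O-benzyl-8-bromoepicatechin], via chroman-4-ol 14 (not isolated), via dimer 15 (not isolated)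
Conditions: BF3·OEt2 (2.5 equiv), 4 Å MS, CH2Cl2, −78 → −30 °C; 13 (2.2 equiv) added over 3 h to 3 (1.0 equiv)
Reagents that add atoms: none
Why: Proposed new method: BF3 activation of the aldehyde triggers a six-ring intramolecular Friedel–Crafts hydroxyalkylation at the only free ortho carbon of the bromophloroglucinol ether (closest precedent: Lewis-acid cyclisation of 3-aryloxypropanals to chroman-4-ols), the doubly activated benzylic alcohol 14 ionises to the same C4 cation used in 4-hydroxy/4-alkoxyflavan procyanidin couplings and is trapped at C6 of 3 (C8 blocked) anti to the pseudo-axial 3-OBn to give the 4β (3,4-trans) bond, and dimer 15, whose only free A-ring carbon is C6 of the new unit, repeats the sequence with a second 13, so two pyran rings, two interflavan bonds and two C4 stereocentres form in one flask with chain length set by stoichiometry.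

Step 10
Reactants: 16 [3,5,7,3',4'-penta-O-benzyl-8-bromoepicatechin]-(4β→6)-[3,5,7,3',4'-penta-O-benzyl-8-bromoepicatechin]-(4β→6)-[5,7,3',4'-tetra-O-benzyl-8-bromoepicatechin]
Product: 17 epicatechin-(4β→6)-epicatechin-(4β→6)-epicatechin (CNP0163146.2)
Conditions: H2 (1 atm), Pd(OH)2/C, Et3N (3.5 equiv), THF/MeOH/H2O, rt
Reagents that add atoms: none
Why: Catalytic hydrogenolysis removes all fourteen O-benzyl groups and, with Et3N taking up HBr, the three aryl bromides, without touching any stereocentre.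

**Compound list**
1 | (−)-epicatechin, (2R,3R) | O[C@@H]1Cc2c(O)cc(O)cc2O[C@@H]1c1ccc(O)c(O)c1 | starting material
2 | 5,7,3',4'-tetra-O-benzyl-(−)-epicatechin, (2R,3R) | O[C@@H]1Cc2c(OCc3ccccc3)cc(OCc3ccccc3)cc2O[C@@H]1c1ccc(OCc2ccccc2)c(OCc2ccccc2)c1 | intermediate
3 | 8-bromo-5,7,3',4'-tetra-O-benzyl-(−)-epicatechin, (2R,3R) | O[C@@H]1Cc2c(OCc3ccccc3)cc(OCc3ccccc3)c(Br)c2O[C@@H]1c1ccc(OCc2ccccc2)c(OCc2ccccc2)c1 | intermediate
4 | 3,5-bis(benzyloxy)phenol | Oc1cc(OCc2ccccc2)cc(OCc2ccccc2)c1 | starting material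
5 | 2-bromo-3,5-bis(benzyloxy)phenol | Oc1cc(OCc2ccccc2)cc(OCc2ccccc2)c1Br | intermediate
6 | 4-bromo-1,2-bis(benzyloxy)benzene | Brc1ccc(OCc2ccccc2)c(OCc2ccccc2)c1 | starting material
7 | (R)-2,2-dimethyl-1,3-dioxolane-4-carbaldehyde (D-glyceraldehyde acetonide) | CC1(C)OC[C@@H](O1)C=O | starting material
8 | [3,4-bis(benzyloxy)phenyl]magnesium bromide | Br[Mg]c1ccc(OCc2ccccc2)c(OCc2ccccc2)c1 | intermediate
9 | (S)-[3,4-bis(benzyloxy)phenyl][(4R)-2,2-dimethyl-1,3-dioxolan-4-yl]methanol (anti adduct) | CC1(C)OC[C@@H](O1)[C@@H](O)c1ccc(OCc2ccccc2)c(OCc2ccccc2)c1 | intermediate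
10 | (4R)-4-[(R)-[3,4-bis(benzyloxy)phenyl][2-bromo-3,5-bis(benzyloxy)phenoxy]methyl]-2,2-dimethyl-1,3-dioxolane | CC1(C)OC[C@@H](O1)[C@@H](c1ccc(OCc2ccccc2)c(OCc2ccccc2)c1)Oc1cc(OCc2ccccc2)cc(OCc2ccccc2)c1Br | intermediate
11 | (4R)-4-[(R)-[3,4-bis(benzyloxy)phenyl][2-bromo-3,5-bis(benzyloxy)phenoxy]methyl]-2-phenyl-1,3-dioxolane, both epimers at the acetal carbon | c1ccccc1C1OC[C@@H](O1)[C@@H](c1ccc(OCc2ccccc2)c(OCc2ccccc2)c1)Oc1cc(OCc2ccccc2)cc(OCc2ccccc2)c1Br | intermediate
12 | (2R,3R)-2-(benzyloxy)-3-[3,4-bis(benzyloxy)phenyl]-3-[2-bromo-3,5-bis(benzyloxy)phenoxy]propan-1-ol | OC[C@@H](OCc1ccccc1)[C@@H](c1ccc(OCc2ccccc2)c(OCc2ccccc2)c1)Oc1cc(OCc2ccccc2)cc(OCc2ccccc2)c1Br | intermediate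
13 | (2S,3R)-2-(benzyloxy)-3-[3,4-bis(benzyloxy)phenyl]-3-[2-bromo-3,5-bis(benzyloxy)phenoxy]propanal | O=C[C@@H](OCc1ccccc1)[C@@H](c1ccc(OCc2ccccc2)c(OCc2ccccc2)c1)Oc1cc(OCc2ccccc2)cc(OCc2ccccc2)c1Br | intermediate
14 | (2R,3R)-3,5,7-tris(benzyloxy)-2-[3,4-bis(benzyloxy)phenyl]-8-bromochroman-4-ol, both C4 epimers | c1c(OCc3ccccc3)c(Br)c2c(c1OCc3ccccc3)C(O)[C@@H](OCc1ccccc1)[C@@H](c1ccc(OCc3ccccc3)c(OCc3ccccc3)c1)O2 | intermediate
15 | [3,5,7,3',4'-penta-O-benzyl-8-bromoepicatechin]-(4β→6)-[5,7,3',4'-tetra-O-benzyl-8-bromoepicatechin]; both units (2R,3R), C4 aryl trans to O3 | c1c(OCc4ccccc4)c(Br)c2c(c1OCc4ccccc4)[C@H](c1c(OCc4ccccc4)c(Br)c3c(c1OCc4ccccc4)C[C@@H](O)[C@@H](c1ccc(OCc4ccccc4)c(OCc4ccccc4)c1)O3)[C@@H](OCc4ccccc4)[C@@H](c1ccc(OCc4ccccc4)c(OCc4ccccc4)c1)O2 | intermediate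
16 | [3,5,7,3',4'-penta-O-benzyl-8-bromoepicatechin]-(4β→6)-[3,5,7,3',4'-penta-O-benzyl-8-bromoepicatechin]-(4β→6)-[5,7,3',4'-tetra-O-benzyl-8-bromoepicatechin]; all units (2R,3R), both C4 aryl bonds trans to O3 | C(c4ccccc4)Oc1cc(OCc4ccccc4)c2c(c1Br)O[C@H](c1ccc(OCc4ccccc4)c(OCc4ccccc4)c1)[C@H](OCc4ccccc4)[C@H]2c1c(OCc4ccccc4)c(Br)c2c(c1OCc4ccccc4)[C@H](c1c(OCc4ccccc4)c(Br)c3c(c1OCc4ccccc4)C[C@@H](O)[C@@H](c1ccc(OCc4ccccc4)c(OCc4ccccc4)c1)O3)[C@@H](OCc4ccccc4)[C@@H](c1ccc(OCc4ccccc4)c(OCc4ccccc4)c1)O2 | intermediate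
17 | epicatechin-(4β→6)-epicatechin-(4β→6)-epicatechin (CNP0163146.2) | Oc1cc(O)c2c(c1)O[C@H](c1ccc(O)c(O)c1)[C@H](O)[C@H]2c1c(O)cc2c(c1O)[C@H](c1c(O)cc3c(c1O)C[C@@H](O)[C@@H](c1ccc(O)c(O)c1)O3)[C@@H](O)[C@@H](c1ccc(O)c(O)c1)O2 | target

**Step count and risks**
Total: 10 steps. Longest linear sequence: 7 steps (steps 4 to 10).

Most likely to fail, step 9. The one-flask double annulation gives a spread of chain lengths; about 30% of 16 is expected, beside dimer 15 (recyclable with one more equivalent of 13) and tetramer. Fallback: the ring-forming cascade is given up and the upper units are taken from epicatechin. It sets out from 3: benzylation of O3 (NaH, BnBr, DMF) gives the pentabenzyl ether F1, and oxidation at C4 with DDQ in CH2Cl2 containing ethylene glycol gives the 4β-(2-hydroxyethoxy) ether F2. F2 with excess 3 (BF3·OEt2 or TiCl4, CH2Cl2, −78 °C) gives 15, now isolated, and a second coupling of F2 with 15 comes back to the route at 16.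

Second, step 5. The electron-rich benzylic carbinol may ionise, which erodes the inversion, and the ortho-bromophenol is hindered. Fallback: the ether is made by epoxide opening instead. It sets out from 6 and uses 5:
- Coupling of 6 with propargyl alcohol (PdCl2(PPh3)2, CuI, Et3N, 70 °C) gives the arylpropynol F3.
- Semi-hydrogenation (H2, Pd/CaCO3 poisoned with Pb(OAc)2, quinoline) gives the (Z)-allylic alcohol F4.
- Sharpless epoxidation (Ti(OiPr)4, D-(−)-diethyl tartrate, tBuOOH, 4 Å MS, −20 °C) gives the cis-epoxy alcohol F5.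
- Ti(OiPr)4-mediated opening at the benzylic carbon by phenol 5, with inversion, gives the diol F6.
- PhCH(OMe)2 with CSA comes back to the route at 11.

Third, step 4. The Felkin selectivity of the aryl Grignard addition may be only about 3–4:1. Fallback: the carbinol centre is set by reduction instead of addition. It sets out from the anti/syn mixture of 9: Dess–Martin oxidation gives the aryl ketone F7, and chelation-controlled reduction with Zn(BH4)2 (Et2O, −40 °C), hydride entering on the face of the small α-hydrogen of the zinc chelate, converges both epimers and comes back to the route at 9.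

**Further compounds**
F1 | step 9 | 3,5,7,3',4'-penta-O-benzyl-8-bromo-(−)-epicatechin, (2R,3R) | c1c(OCc4ccccc4)c(Br)c2c(c1OCc4ccccc4)C[C@@H](OCc4ccccc4)[C@@H](c1ccc(OCc4ccccc4)c(OCc4ccccc4)c1)O2
F2 | step 9 | 3,5,7,3',4'-penta-O-benzyl-8-bromo-4β-(2-hydroxyethoxy)-(−)-epicatechin, (2R,3R), C4 oxygen trans to O3 | c1c(OCc4ccccc4)c(Br)c2c(c1OCc4ccccc4)[C@H](OCCO)[C@@H](OCc4ccccc4)[C@@H](c1ccc(OCc4ccccc4)c(OCc4ccccc4)c1)O2
F3 | step 5 | 3-[3,4-bis(benzyloxy)phenyl]prop-2-yn-1-ol | OCC#Cc1ccc(OCc2ccccc2)c(OCc2ccccc2)c1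
F4 | step 5 | (Z)-3-[3,4-bis(benzyloxy)phenyl]prop-2-en-1-ol | OC/C=C\c1ccc(OCc2ccccc2)c(OCc2ccccc2)c1
F5 | step 5 | [(2R,3S)-3-[3,4-bis(benzyloxy)phenyl]oxiran-2-yl]methanol (cis) | OC[C@H]1O[C@H]1c1ccc(OCc2ccccc2)c(OCc2ccccc2)c1
F6 | step 5 | (2R,3R)-3-[3,4-bis(benzyloxy)phenyl]-3-[2-bromo-3,5-bis(benzyloxy)phenoxy]propane-1,2-diol | OC[C@@H](O)[C@@H](c1ccc(OCc2ccccc2)c(OCc2ccccc2)c1)Oc1cc(OCc2ccccc2)cc(OCc2ccccc2)c1Br
F7 | step 4 | [3,4-bis(benzyloxy)phenyl][(4R)-2,2-dimethyl-1,3-dioxolan-4-yl]methanone | CC1(C)OC[C@@H](O1)C(=O)c1ccc(OCc2ccccc2)c(OCc2ccccc2)c1
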